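**Plan**

1. Ring atoms are numbered as in the name of 22: C1 bears CH2OH, C1=C2 is (E), C5=C6 is (Z), C8 (R) carries the side chain, C11=C12 is (E). The unit C2(H)=C1(CH2OH)–C14, with the C2 hydrogen cis to CH2OH, is the retron of an alkoxide-anchored anti-carbometalation of a 2-alkyn-1-ol. The first cut is therefore ring bond C1–C14, giving the open-chain bromo alkynol 18.
2. Further cuts: C3–C4 and C1–CH2OH (propyne dianion, then formaldehyde, on a (Z)-allylic bromide), C5=C6 (Still–Gennari), C7–C8 (Johnson–Claisen with chirality transfer), the prenyl terminus (cross-metathesis), the carbinol C–C bond (Brown allylation), the side-chain C=C (Wittig) and C9–C10 (first Johnson–Claisen).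
3. Forward: one linear chain is grown from aldehyde 1 in thirteen steps. The only ring, the 14-membered carbocycle, is closed last by a CuI-catalysed intramolecular anti-carbomagnesiation that also sets the C1=C2 geometry and leaves the CH2OH group free.
4. Stereochemistry: C8 comes from a reagent-controlled Brown allylation (carbinol centre), relayed 1,3 by the chair Johnson–Claisen rearrangement. The (E) alkenes come from the two Johnson–Claisen steps, the (Z) alkene from the Still–Gennari olefination.

Key step: step 14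

Remark on the chemistry: aldehyde 1 and all reagents named under Conditions are taken as commercial; the enantiomeric purity of the route is set in step 5 and is assumed to pass unchanged through step 7. TBS = tert-butyldimethylsilyl.

**Route**

Step 1
Reactants: 1 3-[(tert-butyldimethylsilyl)oxy]propanal
Product: 2 rac-5-[(tert-butyldimethylsilyl)oxy]-2-methylpent-1-en-3-ol
Conditions: isopropenylmagnesium bromide, THF, −78 → 0 °C; aq NH4Cl
Reagents that add atoms: isopropenylmagnesium bromide, CC(=C)[Mg]Br
Why: Grignard 1,2-addition to the aldehyde; the racemic carbinol centre needs no control because it becomes an sp2 carbon in step 2.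

Step 2
Reactants: 2 rac-5-[(tert-butyldimethylsilyl)oxy]-2-methylpent-1-en-3-ol
Product: 4 ethyl (4E)-7-[(tert-butyldimethylsilyl)oxy]-4-methylhept-4-enoate, via ketene acetal 3 (not isolated)
Conditions: MeC(OEt)3 (6 equiv), EtCO2H (cat.), 140 °C, EtOH distilled off
Reagents that add atoms: triethyl orthoacetate, CC(OCC)(OCC)OCC
Why: Johnson–Claisen rearrangement through ketene acetal 3 in a chair transition state with the CH2CH2OTBS chain equatorial, which should give the (E)-trisubstituted alkene (C11=C12 of 22) and the C9–C10 bond.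

Step 3
Reactants: 4 ethyl (4E)-7-[(tert-butyldimethylsilyl)oxy]-4-methylhept-4-enoate
Product: 5 (4E)-7-[(tert-butyldimethylsilyl)oxy]-4-methylhept-4-enal
Conditions: i-Bu2AlH (1.05 equiv), CH2Cl2, −78 °C; aq potassium sodium tartrate
Reagents that add atoms: none
Why: Partial ester reduction by i-Bu2AlH at −78 °C should stop at the aluminium hemiacetal, which gives the aldehyde on work-up; silyl ether and alkene are inert.

Step 4
Reactants: 5 (4E)-7-[(tert-butyldimethylsilyl)oxy]-4-methylhept-4-enal
Product: 6 (2E,6E)-9-[(tert-butyldimethylsilyl)oxy]-2,6-dimethylnona-2,6-dienal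
Conditions: Ph3P=C(Me)CHO, toluene, 90 °C
Reagents that add atoms: 2-(triphenylphosphoranylidene)propanal, CC(C=O)=P(c1ccccc1)(c1ccccc1)c1ccccc1
Why: Wittig olefination with a stabilised ylide, which should give the (E)-2-methyl enal selectively.

Step 5
Reactants: 6 (2E,6E)-9-[(tert-butyldimethylsilyl)oxy]-2,6-dimethylnona-2,6-dienal
Product: 8 (4R,5E,9E)-12-[(tert-butyldimethylsilyl)oxy]-5,9-dimethyldodeca-1,5,9-trien-4-ol, via borinate ester 7 (not isolated)
Conditions: (+)-Ipc2BOMe, allylmagnesium bromide, Et2O, −78 → 20 °C; then 6, Et2O, −78 °C; NaOH, H2O2, 20 °C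
Reagents that add atoms: allylmagnesium bromide, C=CC[Mg]Br
Why: Brown allylation through a closed six-membered chair transition state; the allylborane from (+)-Ipc2BOMe (made from (−)-α-pinene) should add to the Re face of the aldehyde in 1,2-fashion and set the (R)-carbinol.

Step 6
Reactants: 8 (4R,5E,9E)-12-[(tert-butyldimethylsilyl)oxy]-5,9-dimethyldodeca-1,5,9-trien-4-ol
Product: 9 (5R,6E,10E)-13-[(tert-butyldimethylsilyl)oxy]-2,6,10-trimethyltrideca-2,6,10-trien-5-ol
Conditions: second-generation Grubbs catalyst (5 mol %), 2-methyl-2-butene (large excess), CH2Cl2, 40 °C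
Reagents that add atoms: 2-methyl-2-butene, CC=C(C)C
Why: Olefin cross-metathesis of the monosubstituted alkene with excess 2-methyl-2-butene should install the isopropylidene terminus; the trisubstituted alkenes are too hindered to compete and the free alcohol is tolerated.

Step 7
Reactants: 9 (5R,6E,10E)-13-[(tert-butyldimethylsilyl)oxy]-2,6,10-trimethyltrideca-2,6,10-trien-5-ol
Product: 11 ethyl (3R,4E)-3-[(3E)-6-[(tert-butyldimethylsilyl)oxy]-3-methylhex-3-en-1-yl]-4,8-dimethylnona-4,7-dienoate, via ketene acetal 10 (not isolated)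
Conditions: MeC(OEt)3 (8 equiv), EtCO2H (cat.), 140 °C, EtOH distilled off
Reagents that add atoms: triethyl orthoacetate, CC(OCC)(OCC)OCC
Why: Johnson–Claisen rearrangement with 1,3-chirality transfer: in the chair transition state the prenyl-bearing CH2 group sits equatorial, so the new side-chain alkene should be (E) and the C7–C8 bond forms on the face from which the C–O bond leaves, turning the (R)-carbinol into (R)-configured C8.

Step 8
Reactants: 11 ethyl (3R,4E)-3-[(3E)-6-[(tert-butyldimethylsilyl)oxy]-3-methylhex-3-en-1-yl]-4,8-dimethylnona-4,7-dienoate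
Product: 12 (3R,4E)-3-[(3E)-6-[(tert-butyldimethylsilyl)oxy]-3-methylhex-3-en-1-yl]-4,8-dimethylnona-4,7-dienal
Conditions: i-Bu2AlH (1.05 equiv), CH2Cl2, −78 °C; aq potassium sodium tartrate
Reagents that add atoms: none
Why: Partial ester reduction as in step 3; the stereocentre is β to the carbonyl group and cannot epimerise.

Step 9
Reactants: 12 (3R,4E)-3-[(3E)-6-[(tert-butyldimethylsilyl)oxy]-3-methylhex-3-en-1-yl]-4,8-dimethylnona-4,7-dienal
Product: 13 methyl (2Z,5R,6E)-5-[(3E)-6-[(tert-butyldimethylsilyl)oxy]-3-methylhex-3-en-1-yl]-2,6,10-trimethylundeca-2,6,9-trienoate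
Conditions: (CF3CH2O)2P(O)CH(Me)CO2Me, KN(SiMe3)2, 18-crown-6, THF, −78 °C
Reagents that add atoms: methyl 2-[bis(2,2,2-trifluoroethoxy)phosphoryl]propanoate, COC(=O)C(C)P(=O)(OCC(F)(F)F)OCC(F)(F)F
Why: Still–Gennari olefination; the electron-poor phosphonate under dissociating conditions should give the (Z)-2-methyl enoate, which places the ester carbon (ring C4) cis to C7 as the (5Z) alkene requires.

Step 10
Reactants: 13 methyl (2Z,5R,6E)-5-[(3E)-6-[(tert-butyldimethylsilyl)oxy]-3-methylhex-3-en-1-yl]-2,6,10-trimethylundeca-2,6,9-trienoate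
Product: 14 (2Z,5R,6E)-5-[(3E)-6-[(tert-butyldimethylsilyl)oxy]-3-methylhex-3-en-1-yl]-2,6,10-trimethylundeca-2,6,9-trien-1-ol
Conditions: i-Bu2AlH (2.3 equiv), CH2Cl2, −78 → 0 °C; aq potassium sodium tartrate
Reagents that add atoms: none
Why: 1,2-Reduction of the enoate to the allylic alcohol by i-Bu2AlH, with the alkene geometry unchanged.

Step 11
Reactants: 14 (2Z,5R,6E)-5-[(3E)-6-[(tert-butyldimethylsilyl)oxy]-3-methylhex-3-en-1-yl]-2,6,10-trimethylundeca-2,6,9-trien-1-ol
Product: 15 (2Z,5R,6E)-5-[(3E)-6-hydroxy-3-methylhex-3-en-1-yl]-2,6,10-trimethylundeca-2,6,9-trien-1-ol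
Conditions: Bu4NF, THF, 0 → 20 °C
Reagents that add atoms: none
Why: Fluoride-induced cleavage of the silyl ether, driven by Si–F bond formation.

Step 12
Reactants: 15 (2Z,5R,6E)-5-[(3E)-6-hydroxy-3-methylhex-3-en-1-yl]-2,6,10-trimethylundeca-2,6,9-trien-1-ol
Product: 16 (2Z,5R,6E)-1-bromo-5-[(3E)-6-bromo-3-methylhex-3-en-1-yl]-2,6,10-trimethylundeca-2,6,9-triene
Conditions: CBr4 (2.5 equiv), PPh3 (2.6 equiv), CH2Cl2, −20 → 0 °C; used at once
Reagents that add atoms: carbon tetrabromide, BrC(Br)(Br)Br
Why: Appel reaction; both primary hydroxyl groups are replaced by SN2 attack of bromide on the alkoxyphosphonium ions under neutral conditions, which should avoid allylic transposition and loss of the (Z) geometry.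

Step 13
Reactants: 16 (2Z,5R,6E)-1-bromo-5-[(3E)-6-bromo-3-methylhex-3-en-1-yl]-2,6,10-trimethylundeca-2,6,9-triene
Product: 18 (6Z,9R,10E)-9-[(3E)-6-bromo-3-methylhex-3-en-1-yl]-6,10,14-trimethylpentadeca-6,10,13-trien-2-yn-1-ol, via lithium acetylide 17 (not isolated)
Conditions: propyne, n-BuLi (2 equiv), TMEDA, Et2O/hexane, −78 → 0 °C (1.0 equiv of dianion); 16, THF, −78 °C; (CH2O)n, −78 → 20 °C; aq NH4Cl
Reagents that add atoms: propyne, CC#C; formaldehyde (from paraformaldehyde), C=O
Why: Propargylation with 1,3-dilithiopropyne, whose sp3 carbanion should alkylate the allylic bromide much faster than the unactivated primary bromide (one equivalent, −78 °C), leaving lithium acetylide 17, which is hydroxymethylated in the same pot; a known one-pot sequence on geranyl-type bromides.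

Step 14
Reactants: 18 (6Z,9R,10E)-9-[(3E)-6-bromo-3-methylhex-3-en-1-yl]-6,10,14-trimethylpentadeca-6,10,13-trien-2-yn-1-ol
Product: 22 [(1E,5Z,8R,11E)-5,11-dimethyl-8-[(2E)-6-methylhepta-2,5-dien-2-yl]cyclotetradeca-1,5,11-trien-1-yl]methanol (CNP0355114.1), via bromomagnesium alkoxide 19 (not isolated), via alkoxide Grignard reagent 20 (not isolated), via cyclic alkenylmagnesium chelate 21 (not isolated)
Conditions: MeMgBr (1.0 equiv), THF, −20 °C; Mg turnings, LiCl, THF, 25 °C (0.1 M); slow addition into CuI (20 mol %), THF, 25 → 40 °C (final 2 mM); aq NH4Cl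
Reagents that add atoms: none
Why: Proposed new method: MeMgBr turns the hydroxyl of 18 into bromomagnesium alkoxide 19 and magnesium insertion into the primary C–Br bond gives the tethered alkylmagnesium 20; with catalytic CuI (monovalent copper) the alkyl carbon (ring C14) is transferred to the alkyne carbon next to the CH2O group (ring C1) while the alkoxide-bound magnesium takes the distal alkyne carbon (ring C2) from the opposite side, giving the five-membered chelate 21 (O–Mg–C2=C1–CH2), which is protonated on work-up. The closest known reaction type is the intermolecular CuI-catalysed anti-carbomagnesiation of propargylic alcohols by Grignard reagents, which gives 2-substituted allylic alcohols through the same cyclic alkenylmagnesium; here it is made intramolecular and ring-forming. The 14-membered ring closes in a 14-endo-dig mode, and because the addition is anti the two ring branches (C3 and C14) end up cis on the new double bond, a geometry that a 14-membered ring should hold without strain. No stereocentre is created; the C1=C2 geometry is fixed by the chelate, which forces magnesium and then hydrogen on C2 to be cis to CH2OH (the (1E) alkene of 22), and C8 and the three existing double bonds are not touched. The step needs regioselectivity for C1, secured because only magnesium on C2 can close a five-membered chelate with the alkoxide, and ring closure over oligomerisation, secured by forming 20 at moderate concentration without copper (uncatalysed addition of alkyl Grignard reagents to alkynols is slow) and feeding it slowly into dilute CuI. The trisubstituted alkenes are inert to carbomagnesiation, and the homoallylic C–Mg bond can only rearrange degenerately through its cyclopropylcarbinyl form.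

**Compound list**

1 | 3-[(tert-butyldimethylsilyl)oxy]propanal | O=CCCO[Si](C)(C)C(C)(C)C | starting material
2 | rac-5-[(tert-butyldimethylsilyl)oxy]-2-methylpent-1-en-3-ol | C=C(C)C(O)CCO[Si](C)(C)C(C)(C)C | intermediate
3 | 1-ethoxyvinyl ether (ketene acetal) of 2 | C=C(OCC)OC(CCO[Si](C)(C)C(C)(C)C)C(C)=C | intermediate
4 | ethyl (4E)-7-[(tert-butyldimethylsilyl)oxy]-4-methylhept-4-enoate | CCOC(=O)CC/C(C)=C/CCO[Si](C)(C)C(C)(C)C | intermediate
5 | (4E)-7-[(tert-butyldimethylsilyl)oxy]-4-methylhept-4-enal | O=CCC/C(C)=C/CCO[Si](C)(C)C(C)(C)C | intermediate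
6 | (2E,6E)-9-[(tert-butyldimethylsilyl)oxy]-2,6-dimethylnona-2,6-dienal | O=C/C(C)=C/CC/C(C)=C/CCO[Si](C)(C)C(C)(C)C | intermediate
7 | diisopinocampheylborinate ester of 8 | C=CC[C@@H](OB([C@H]1C[C@H]2C[C@@H]([C@@H]1C)C2(C)C)[C@H]1C[C@H]2C[C@@H]([C@@H]1C)C2(C)C)/C(C)=C/CC/C(C)=C/CCO[Si](C)(C)C(C)(C)C | intermediate
8 | (4R,5E,9E)-12-[(tert-butyldimethylsilyl)oxy]-5,9-dimethyldodeca-1,5,9-trien-4-ol | C=CC[C@@H](O)/C(C)=C/CC/C(C)=C/CCO[Si](C)(C)C(C)(C)C | intermediate
9 | (5R,6E,10E)-13-[(tert-butyldimethylsilyl)oxy]-2,6,10-trimethyltrideca-2,6,10-trien-5-ol | CC(C)=CC[C@@H](O)/C(C)=C/CC/C(C)=C/CCO[Si](C)(C)C(C)(C)C | intermediate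
10 | 1-ethoxyvinyl ether (ketene acetal) of 9 | CC(C)=CC[C@@H](OC(=C)OCC)/C(C)=C/CC/C(C)=C/CCO[Si](C)(C)C(C)(C)C | intermediate
11 | ethyl (3R,4E)-3-[(3E)-6-[(tert-butyldimethylsilyl)oxy]-3-methylhex-3-en-1-yl]-4,8-dimethylnona-4,7-dienoate | CCOC(=O)C[C@@H](CC/C(C)=C/CCO[Si](C)(C)C(C)(C)C)/C(C)=C/CC=C(C)C | intermediate
12 | (3R,4E)-3-[(3E)-6-[(tert-butyldimethylsilyl)oxy]-3-methylhex-3-en-1-yl]-4,8-dimethylnona-4,7-dienal | O=CC[C@@H](CC/C(C)=C/CCO[Si](C)(C)C(C)(C)C)/C(C)=C/CC=C(C)C | intermediate
13 | methyl (2Z,5R,6E)-5-[(3E)-6-[(tert-butyldimethylsilyl)oxy]-3-methylhex-3-en-1-yl]-2,6,10-trimethylundeca-2,6,9-trienoate | COC(=O)/C(C)=C\C[C@@H](CC/C(C)=C/CCO[Si](C)(C)C(C)(C)C)/C(C)=C/CC=C(C)C | intermediate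
14 | (2Z,5R,6E)-5-[(3E)-6-[(tert-butyldimethylsilyl)oxy]-3-methylhex-3-en-1-yl]-2,6,10-trimethylundeca-2,6,9-trien-1-ol | OC/C(C)=C\C[C@@H](CC/C(C)=C/CCO[Si](C)(C)C(C)(C)C)/C(C)=C/CC=C(C)C | intermediate
15 | (2Z,5R,6E)-5-[(3E)-6-hydroxy-3-methylhex-3-en-1-yl]-2,6,10-trimethylundeca-2,6,9-trien-1-ol | OC/C(C)=C\C[C@@H](CC/C(C)=C/CCO)/C(C)=C/CC=C(C)C | intermediate
16 | (2Z,5R,6E)-1-bromo-5-[(3E)-6-bromo-3-methylhex-3-en-1-yl]-2,6,10-trimethylundeca-2,6,9-triene | BrC/C(C)=C\C[C@@H](CC/C(C)=C/CCBr)/C(C)=C/CC=C(C)C | intermediate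
17 | lithium acetylide from propargylation of 16 | [Li]C#CCC/C(C)=C\C[C@@H](CC/C(C)=C/CCBr)/C(C)=C/CC=C(C)C | intermediate
18 | (6Z,9R,10E)-9-[(3E)-6-bromo-3-methylhex-3-en-1-yl]-6,10,14-trimethylpentadeca-6,10,13-trien-2-yn-1-ol | OCC#CCC/C(C)=C\C[C@@H](CC/C(C)=C/CCBr)/C(C)=C/CC=C(C)C | intermediate
19 | bromomagnesium alkoxide of 18 | Br[Mg]OCC#CCC/C(C)=C\C[C@@H](CC/C(C)=C/CCBr)/C(C)=C/CC=C(C)C | intermediate
20 | bromomagnesium alkoxide of 18 with C–MgBr in place of C–Br | Br[Mg]OCC#CCC/C(C)=C\C[C@@H](CC/C(C)=C/CC[Mg]Br)/C(C)=C/CC=C(C)C | intermediate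
21 | macrocyclic alkenylmagnesium chelate (Mg bridging the alkoxide oxygen and ring C2) | CC(C)=CC/C=C(\C)[C@H]1C/C=C(/C)CC/C2=C(/CO[Mg]2)CC/C=C(\C)CC1 | intermediate
22 | [(1E,5Z,8R,11E)-5,11-dimethyl-8-[(2E)-6-methylhepta-2,5-dien-2-yl]cyclotetradeca-1,5,11-trien-1-yl]methanol (CNP0355114.1) | CC(C)=CC/C=C(\C)[C@H]1C/C=C(/C)CC/C=C(/CO)CC/C=C(\C)CC1 | target

**Step count and risks**

Total step count: 14. Longest linear sequence: 14 steps (fully linear from 1).

Steps most likely to fail:

Step 14 (proposed new method). The tethered alkylmagnesium may add too slowly to the internal alkynol, so that it is only protonated on work-up, or it may add intermolecularly and give oligomers. The fallback uses known chemistry, sets out from 18 and comes back at 22. Ruthenium-catalysed trans-hydrostannation of the propargylic alcohol ([Cp*RuCl]4, Bu3SnH, CH2Cl2, 20 °C) puts tin on the alkyne carbon next to the carbinol and hydrogen trans to it, giving the (Z)-2-stannyl allylic alcohol F1. Iodine (CH2Cl2, 0 °C) replaces tin with retention and gives the (Z)-2-iodo allylic alcohol F2. A nickel-catalysed reductive cross-electrophile coupling of the alkenyl iodide with the primary alkyl bromide (NiBr2(glyme), 4,4′-di-tert-butyl-2,2′-bipyridine, Mn, NaI, N,N-dimethylacetamide, slow addition, final 2 mM) then closes the same C1–C14 bond with retention of the alkene geometry and should give 22.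

Step 13. Chemoselectivity between the two bromides may be lost: the dianion or the acetylide may also substitute the unactivated primary bromide, or the acetylide may be captured incompletely by formaldehyde. The fallback separates the two halides by leaving-group class instead of by rate; it sets out from 15 and comes back at 22. N-Chlorosuccinimide and PPh3 (THF, 0 °C) give the dichloride F3. 1,3-Dilithiopropyne followed by paraformaldehyde, as in step 13, gives the chloro alkynol F4; a primary alkyl chloride is known to survive this reagent. NaI in refluxing acetone gives the iodo alkynol F5, which enters the ring closure of step 14 (Mg insertion into the iodide at 0 → 20 °C) and should give 22.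

Step 5. Facial selectivity of allyl transfer to the α-branched enal may be insufficient, and no later step can correct the enantiomeric ratio, because step 7 only relays it. The fallback sets the carbinol by catalyst-controlled ketone reduction and bypasses steps 5 and 6; it sets out from 6 and comes back at 9. α-Selective addition of prenylbarium chloride (prenyl chloride, barium from BaI2 and lithium biphenylide, THF, −78 °C) gives the racemic prenyl carbinol F6. MnO2 (CH2Cl2) oxidises it to the enone F7. CBS reduction ((S)-2-methyl-CBS-oxazaborolidine, catecholborane, toluene, −78 °C), with the α-methyl alkenyl group as the large substituent, should give (R)-configured 9.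

Further compounds
F1 | step 14 | (2Z,6Z,9R,10E)-9-[(3E)-6-bromo-3-methylhex-3-en-1-yl]-6,10,14-trimethyl-2-(tributylstannyl)pentadeca-2,6,10,13-tetraen-1-ol | OC/C(=C/CC/C(C)=C\C[C@@H](CC/C(C)=C/CCBr)/C(C)=C/CC=C(C)C)[Sn](CCCC)(CCCC)CCCC
F2 | step 14 | (2Z,6Z,9R,10E)-9-[(3E)-6-bromo-3-methylhex-3-en-1-yl]-2-iodo-6,10,14-trimethylpentadeca-2,6,10,13-tetraen-1-ol | OC/C(I)=C/CC/C(C)=C\C[C@@H](CC/C(C)=C/CCBr)/C(C)=C/CC=C(C)C
F3 | step 13 | (2Z,5R,6E)-1-chloro-5-[(3E)-6-chloro-3-methylhex-3-en-1-yl]-2,6,10-trimethylundeca-2,6,9-triene | ClC/C(C)=C\C[C@@H](CC/C(C)=C/CCCl)/C(C)=C/CC=C(C)C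
F4 | step 13 | (6Z,9R,10E)-9-[(3E)-6-chloro-3-methylhex-3-en-1-yl]-6,10,14-trimethylpentadeca-6,10,13-trien-2-yn-1-ol | OCC#CCC/C(C)=C\C[C@@H](CC/C(C)=C/CCCl)/C(C)=C/CC=C(C)C
F5 | step 13 | (6Z,9R,10E)-9-[(3E)-6-iodo-3-methylhex-3-en-1-yl]-6,10,14-trimethylpentadeca-6,10,13-trien-2-yn-1-ol | OCC#CCC/C(C)=C\C[C@@H](CC/C(C)=C/CCI)/C(C)=C/CC=C(C)C
F6 | step 5 | rac-(6E,10E)-13-[(tert-butyldimethylsilyl)oxy]-2,6,10-trimethyltrideca-2,6,10-trien-5-ol | CC(C)=CCC(O)/C(C)=C/CC/C(C)=C/CCO[Si](C)(C)C(C)(C)C
F7 | step 5 | (6E,10E)-13-[(tert-butyldimethylsilyl)oxy]-2,6,10-trimethyltrideca-2,6,10-trien-5-one | CC(C)=CCC(=O)/C(C)=C/CC/C(C)=C/CCO[Si](C)(C)C(C)(C)C
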